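**Plan**
Cuts, in retrosynthetic order: the C7 carbinol goes back to the α‑methylene ketone and C8=C19 to a C19 oxygen leaving group. Then follow C4–C5 (ring opening to a seco acid), C6–C7 (vinyl Grignard), C12–C13 (B‑alkyl Suzuki), C13=C14 (Wittig), C8–C19 and C8–C9 (enolate chemistry), and the carvone ring bond that hides C14 and the carboxyl carbon.
Enabling feature: C4 is the fully substituted carbon of the oxane ring (ring O, C18 methyl, C3, C5). A radical there is tertiary and α‑oxygenated, hence nucleophilic, and C5–C6–C7(=O) is the imprint such a radical leaves on a vinyl ketone.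
Forward order: the oxane is made first, as the O–C15 bridge of a 2‑oxabicyclo[2.2.2]octanone built on (R)‑carvone. The carbocyclic bridge is cleaved to C4–CO2H and C14–CHO, the C5–C12 chain is joined at C12–C13, and the 14‑membered carbocycle is closed last at C4–C5.
Stereochemistry: C1 comes from (R)‑carvone and C3 from the Luche reduction to cis‑carveol. C4 is rebuilt in the radical step by the C1 tether, matched with shielding by the C3 silyl ether, and C7 is set by (S)‑CBS reduction. The 11E geometry comes from syn‑hydrozirconation and stereoretentive coupling. C8 is auxiliary‑controlled and is erased at the end.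

Key step: step 22

Remark: compounds 1–9 carry p‑menthane numbers (C1 = C–CH3, C2 = former C=O, C4 = CH bearing C8, β = face of the C4 side chain) and cembrane numbers are used from 10 on; the C8 configuration is assumed to be without consequence because step 24 erases it.

Step 1
Reactants: 1 (R)‑(−)‑carvone
Product: 2 (−)‑cis‑carveol, (1R,5R)‑2‑methyl‑5‑(prop‑1‑en‑2‑yl)cyclohex‑2‑en‑1‑ol (OH cis to isopropenyl)
Conditions: NaBH4, CeCl3·7H2O, MeOH, −20 °C
Reagents that add atoms: none
Why: Luche reduction: the cerium‑activated carbonyl takes hydride 1,2 and axially (from the face opposite the side chain) in the half‑chair with equatorial isopropenyl, so the new C2 carbinol (future C3) is cis to the C4 side chain.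

Step 2
Reactants: 2 (−)‑cis‑carveol
Product: 3 (1R,2R,4S,6S)‑1‑methyl‑4‑(prop‑1‑en‑2‑yl)‑7‑oxabicyclo[4.1.0]heptan‑2‑ol (oxirane O, OH and isopropenyl all β)
Conditions: VO(acac)2 (cat.), t‑BuOOH, toluene, 0 °C → rt
Reagents that add atoms: tert‑butyl hydroperoxide, CC(C)(C)OO
Why: Vanadium‑catalysed hydroxyl‑directed epoxidation: the alkoxide‑bound peroxo species delivers oxygen to C1=C6 on the face of the hydroxyl (β) and ignores the remote isopropenyl group, which places C1–O on the face from which it can later reach C8.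

Step 3
Reactants: 3 β‑epoxy alcohol
Product: 4 tert‑butyldimethylsilyl (TBS) ether of 3
Conditions: TBSCl, imidazole, DMAP (cat.), DMF, rt
Reagents that add atoms: tert‑butyldimethylsilyl chloride, CC(C)(C)[Si](C)(C)Cl
Why: Standard silylation of the only hydroxyl; the bulky group is kept until step 23 because it must also shield one face of C4 in step 22.

Step 4
Reactants: 4 epoxy silyl ether
Product: 5 2β‑(TBSO)‑p‑menth‑8‑ene‑1β,6α‑diol (tertiary C1–OH β, secondary C6–OH α)
Conditions: HClO4 (cat.), THF/H2O 3:1, 0 °C → rt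
Reagents that add atoms: water, O
Why: Acid‑catalysed epoxide hydrolysis under Fürst–Plattner (trans‑diaxial) control: water attacks the secondary C6 from the α face, a position also favoured by inductive deactivation of C1 by the neighbouring silyloxy group, so the C1–O bond keeps its β orientation, as in the hydrolysis of the analogous limonene oxide.

Step 5
Reactants: 5 diol
Product: 7 2β‑(TBSO)‑1,8‑epoxy‑p‑menthan‑6α‑ol (1,3,3‑trimethyl‑2‑oxabicyclo[2.2.2]octane core; OTBS on the side of the O bridge, OH anti to it), via organomercury trifluoroacetate 6 (not isolated)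
Conditions: Hg(O2CCF3)2, THF, 0 °C → rt; then aq. NaOH, NaBH4, 0 °C
Reagents that add atoms: none
Why: Intramolecular oxymercuration–reductive demercuration: of the two free hydroxyls only the tertiary C1–OH shares the β face with the isopropenyl group, and its Markovnikov attack on the mercurinium ion at C8 closes the 1,8‑cineole ether (the future oxane O–C15 bond), a classical route to di‑tertiary ethers.

Step 6
Reactants: 7 bicyclic alcohol
Product: 8 2β‑(TBSO)‑1,8‑epoxy‑p‑menthan‑6‑one
Conditions: Dess–Martin periodinane, CH2Cl2, rt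
Reagents that add atoms: none
Why: Dess–Martin oxidation of the single free secondary alcohol under neutral conditions that leave the silyl ether and the bridged ether untouched.

Step 7
Reactants: 8 bicyclic ketone
Product: 9 6‑(trimethylsilyloxy)‑2β‑(TBSO)‑1,8‑epoxy‑p‑menth‑5‑ene
Conditions: TMSOTf, Et3N, CH2Cl2, 0 °C
Reagents that add atoms: trimethylsilyl triflate, C[Si](C)(C)OS(=O)(=O)C(F)(F)F
Why: Soft enolisation–silylation: C1 is quaternary, so the ketone can enolise only towards C5 and a single silyl enol ether should result.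

Step 8
Reactants: 9 silyl enol ether
Product: 11 (2R,3R,5R)‑5‑formyl‑2,6,6‑trimethyl‑3‑(TBSO)oxane‑2‑carboxylic acid (CO2H on C4 and CHO on C1 cis, OTBS trans to both), via trimethylsilyl ester 10 (not isolated)
Conditions: O3, CH2Cl2, −78 °C; Me2S, −78 °C → rt; aqueous work‑up
Reagents that add atoms: ozone, [O-][O+]=O
Why: Ozonolysis of a silyl enol ether: the oxygen‑bearing alkene carbon leaves as the silyl carboxylate (hydrolysed on work‑up) and the CH carbon as the aldehyde, so the two termini emerge differentiated and cis on the oxane because they were one bridge, with C1, C3 and C4 untouched.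

Step 9
Reactants: 11 aldehyde acid
Product: 12 methyl (2R,3R,5R)‑5‑formyl‑2,6,6‑trimethyl‑3‑(TBSO)oxane‑2‑carboxylate
Conditions: TMSCHN2, toluene/MeOH 4:1, 0 °C
Reagents that add atoms: (trimethylsilyl)diazomethane, C[Si](C)(C)C=[N+]=[N-]
Why: Diazoalkane esterification is neutral and insensitive to hindrance at the acyl carbon because the new C–O bond forms at the methyl carbon, so the epimerisable C1 aldehyde sees no base.

Step 10
Reactants: 12 aldehyde ester
Product: 13 methyl (2R,3R,5S)‑5‑ethenyl‑2,6,6‑trimethyl‑3‑(TBSO)oxane‑2‑carboxylate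
Conditions: Ph3PCH3Br, KHMDS, THF, −78 → 0 °C
Reagents that add atoms: methyltriphenylphosphonium bromide, C[P+](c1ccccc1)(c1ccccc1)c1ccccc1.[Br-]
Why: Wittig methylenation: the non‑stabilised ylide adds to the aldehyde at low temperature faster than it enolises it and leaves the hindered tertiary ester alone, which adds C13.

Step 11
Reactants: 14 pent‑3‑yn‑1‑ol
Product: 16 (E)‑4‑iodopent‑3‑en‑1‑ol, via alkenylzirconocene 15 (not isolated)
Conditions: Cp2ZrHCl (2.5 equiv), THF, rt → 40 °C; then I2, 0 °C
Reagents that add atoms: iodine, II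
Why: Hydrozirconation–iodinolysis: syn addition of H–Zr, equilibration by excess reagent to the less hindered methyl‑bearing carbon and Zr/I exchange with retention should give the (E)‑2‑iodoalkene that carries the 11E geometry.

Step 12
Reactants: 16 iodo alcohol
Product: 17 (E)‑2,5‑diiodopent‑2‑ene
Conditions: I2, PPh3, imidazole, CH2Cl2, 0 °C
Reagents that add atoms: iodine, II
Why: Appel‑type iodination replaces the primary hydroxyl by SN2 displacement of the oxyphosphonium ion and does not touch the vinyl iodide.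

Step 13
Reactants: 18 tert‑butyl acetate; 17 diiodide
Product: 20 tert‑butyl (E)‑6‑iodohept‑5‑enoate, via lithium enolate 19 (not isolated)
Conditions: LDA, THF, −78 °C; then 17, DMPU, −78 → −20 °C
Reagents that add atoms: none
Why: Ester enolate alkylation: the enolate displaces only the sp3 iodide (C8–C9 bond), the vinyl iodide being inert to SN2 attack and to enolates.

Step 14
Reactants: 20 tert‑butyl ester
Product: 21 (E)‑6‑iodohept‑5‑enoic acid
Conditions: TFA/CH2Cl2 1:4, 0 °C → rt
Reagents that add atoms: none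
Why: Acidolysis of the tert‑butyl ester (loss of isobutene) frees the acid without base.

Step 15
Reactants: 21 acid; 22 (R)‑4‑benzyl‑1,3‑oxazolidin‑2‑one
Product: 24 (R)‑4‑benzyl‑3‑[(E)‑6‑iodohept‑5‑enoyl]‑1,3‑oxazolidin‑2‑one, via mixed pivalic anhydride 23 (not isolated)
Conditions: PivCl, Et3N, THF, −20 °C; then 22, LiCl, rt
Reagents that add atoms: none
Why: N‑Acylation of the oxazolidinone auxiliary through the mixed anhydride, which is attacked at its less hindered carbonyl.

Step 16
Reactants: 24 imide
Product: 26 (R)‑4‑benzyl‑3‑[(2S,5E)‑2‑(hydroxymethyl)‑6‑iodohept‑5‑enoyl]‑1,3‑oxazolidin‑2‑one, via chlorotitanium enolate 25 (not isolated)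
Conditions: TiCl4, i‑Pr2NEt, CH2Cl2, 0 °C; then 1,3,5‑trioxane, TiCl4, 0 °C
Reagents that add atoms: 1,3,5‑trioxane, C1OCOCO1
Why: Auxiliary‑controlled hydroxymethylation of the chelated (Z)‑titanium enolate with TiCl4‑activated trioxane: the electrophile comes from the face opposite the benzyl group, which gives (8S) and adds C19.

Step 17
Reactants: 26 β‑hydroxy imide
Product: 27 (2S,5E)‑2‑(hydroxymethyl)‑6‑iodo‑N‑methoxy‑N‑methylhept‑5‑enamide
Conditions: MeONHMe·HCl, AlMe3, CH2Cl2, −10 °C → rt
Reagents that add atoms: N,O‑dimethylhydroxylamine hydrochloride, CNOC.Cl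
Why: Aluminium amide transamination to the Weinreb amide is assisted by the free β‑hydroxyl and releases the auxiliary without epimerisation.

Step 18
Reactants: 27 hydroxy amide
Product: 28 (2S,5E)‑2‑(TBSO‑methyl)‑6‑iodo‑N‑methoxy‑N‑methylhept‑5‑enamide
Conditions: TBSCl, imidazole, DMF, rt
Reagents that add atoms: tert‑butyldimethylsilyl chloride, CC(C)(C)[Si](C)(C)Cl
Why: Silylation of the primary alcohol masks the future exomethylene as CH2OTBS, which is neither a radical acceptor nor a leaving group under mild base.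

Step 19
Reactants: 13 vinyl oxane ester; 28 vinyl iodide
Product: 30 methyl ester/Weinreb amide with the complete C7–C14 chain (1R,3R,4R,8S,11E), via alkylborane 29 (not isolated)
Conditions: 13, 9‑BBN, THF, rt; then 28, Pd(dppf)Cl2 (cat.), AsPh3 (cat.), Cs2CO3, DMF/H2O, rt
Reagents that add atoms: none
Why: B‑alkyl Suzuki–Miyaura coupling: 9‑BBN adds anti‑Markovnikov to the only alkene of 13 and the primary alkyl group is transferred to the vinyl iodide with retention of the E geometry (C12–C13 bond), under conditions tolerated by ester, Weinreb amide and silyl ethers.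

Step 20
Reactants: 30 methyl ester
Product: 31 C4 carboxylic acid/Weinreb amide
Conditions: KOSiMe3, THF, rt → 40 °C; aq. KHSO4
Reagents that add atoms: potassium trimethylsilanolate, C[Si](C)(C)[O-].[K+]
Why: Anhydrous silanolate cleavage, a standard answer to hindered methyl esters, spares the Weinreb amide, the silyl ethers and C8, and it is done at this stage because a vinyl ketone would not survive any ester cleavage.

Step 21
Reactants: 31 acid amide; 32 vinylmagnesium bromide
Product: 34 (2R,3R,5R)‑3‑(TBSO)‑5‑[(3E,7S)‑7‑(TBSO‑methyl)‑3‑methyl‑8‑oxodeca‑3,9‑dien‑1‑yl]‑2,6,6‑trimethyloxane‑2‑carboxylic acid (seco acid with vinyl ketone), via magnesium chelate adduct 33 (not isolated)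
Conditions: 32 (3.5 equiv), THF, −78 → −10 °C; inverse quench into cold 1 M HCl/Et2O
Reagents that add atoms: none
Why: Weinreb ketone synthesis: the first equivalent of Grignard reagent only deprotonates the acid to an unreactive hindered carboxylate, and the next adds to the amide to give a chelate that collapses to the vinyl ketone only on the acidic inverse quench, which also keeps the released amine protonated and away from the enone.

Step 22
Reactants: 34 seco acid
Product: 35 (1R,3R,4S,8S,11E)‑3,19‑bis(TBSO)‑4,15‑epoxycembr‑11‑en‑7‑one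
Conditions: Ir[dF(CF3)ppy]2(dtbbpy)PF6 (2 mol %), K2HPO4, degassed DMF (1 mM, slow addition of 34), 450 nm LEDs, 25 °C
Reagents that add atoms: none
Why: Proposed new method: the excited Ir(III) complex oxidises the carboxylate of 34, CO2 is lost, the tertiary C4 radical (made nucleophilic by the ring oxygen lone pair) adds to the unsubstituted C5 terminus of the tethered vinyl ketone, and the C6 α‑keto radical is reduced by Ir(II) to the enolate and protonated, which closes the catalytic cycle. The closest known reactions are the intermolecular photoredox decarboxylative Giese addition of α‑oxy and tertiary acids to vinyl ketones, its use for peptide macrocyclisation through secondary α‑amino radicals, and tin hydride 14‑endo radical–enone closures of cembranoid chains; new here is a tertiary α‑oxy radical that closes a carbocycle and sets a quaternary centre in one event. The only ring formed is the 14‑membered carbocycle, closed 14‑endo‑trig, the 13‑exo mode being disfavoured by polarity and by substitution at C6. The only new stereocentre, C4, loses the configuration of the acid in the near‑planar radical and should be rebuilt (S) because C5 reaches without strain only the face that carries the C1–C14 arm, and this is also the face left open by the bulky C3 silyl ether, so tether and 1,2‑induction are matched. Chemoselectivity needs a single acceptor and fast intramolecular capture: the exomethylene is held back as CH2OTBS, the electron‑rich C11=C12 bond is polarity‑mismatched with the nucleophilic radical, the silyl ether at C3 cannot migrate as an acyloxy group could, and high dilution suppresses oligomerisation. The weak phosphate base leaves the β‑silyloxy ketone and C8 undisturbed.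

Step 23
Reactants: 35 macrocyclic ketone
Product: 36 (1R,3R,4S,8S,11E)‑3,19‑dihydroxy‑4,15‑epoxycembr‑11‑en‑7‑one
Conditions: HF·pyridine, pyridine/THF, 0 °C → rt
Reagents that add atoms: none
Why: Fluoride‑mediated cleavage of both silyl ethers under mildly acidic conditions avoids retro‑aldol loss of C19 from the β‑hydroxy ketone.

Step 24
Reactants: 36 diol
Product: 38 (1R,3R,4S,11E)‑3‑acetoxy‑4,15‑epoxycembra‑8(19),11‑dien‑7‑one, via diacetate 37 (not isolated)
Conditions: Ac2O, Et3N, DMAP (cat.), CH2Cl2, rt; then DBU, 0 °C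
Reagents that add atoms: acetic anhydride, CC(=O)OC(C)=O
Why: Acetylation of both hydroxyls followed by E1cB elimination: DBU removes the acidic C8–H and expels only the β‑acetoxy group at C19 to give the α‑methylene ketone, whereas the C3 acetate has no acidifying carbonyl next to it and stays.

Step 25
Reactants: 38 α‑methylene ketone
Product: 39 target, (1R,3R,4S,7R,11E)‑3‑acetoxy‑4,15‑epoxycembra‑8(19),11‑dien‑7‑ol
Conditions: (S)‑2‑methyl‑CBS‑oxazaborolidine, catecholborane, toluene, −78 °C; MeOH, aq. NaHCO3
Reagents that add atoms: none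
Why: Corey–Bakshi–Shibata reduction: the ketone binds the (S)‑oxazaborolidine anti to the larger 1,1‑disubstituted alkenyl group (C8) and hydride is delivered 1,2 to the face that gives the (7R)‑allylic alcohol, with catecholborane at low temperature sparing the acetate and both alkenes.

**Compound list**
1 | (R)‑(−)‑carvone | CC1=CC[C@@H](C(C)=C)CC1=O | starting material
2 | (−)‑cis‑carveol | CC1=CC[C@@H](C(C)=C)C[C@H]1O | intermediate
3 | β‑epoxy alcohol | C[C@]12O[C@H]1C[C@@H](C(C)=C)C[C@H]2O | intermediate
4 | TBS ether of 3 | C[C@]12O[C@H]1C[C@@H](C(C)=C)C[C@H]2O[Si](C)(C)C(C)(C)C | intermediate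
5 | 2β‑(TBSO)‑p‑menth‑8‑ene‑1β,6α‑diol | C[C@]1(O)[C@H](O)C[C@@H](C(C)=C)C[C@H]1O[Si](C)(C)C(C)(C)C | intermediate
6 | organomercury trifluoroacetate (C9–Hg, not isolated) | C[C@]12OC(C)(C[Hg]OC(=O)C(F)(F)F)[C@H](C[C@H]1O)C[C@H]2O[Si](C)(C)C(C)(C)C | intermediate
7 | 2β‑(TBSO)‑1,8‑epoxy‑p‑menthan‑6α‑ol | C[C@]12OC(C)(C)[C@H](C[C@H]1O)C[C@H]2O[Si](C)(C)C(C)(C)C | intermediate
8 | 2β‑(TBSO)‑1,8‑epoxy‑p‑menthan‑6‑one | C[C@]12OC(C)(C)[C@H](CC1=O)C[C@H]2O[Si](C)(C)C(C)(C)C | intermediate
9 | TMS enol ether of 8 | C[C@]12OC(C)(C)[C@H](C=C1O[Si](C)(C)C)C[C@H]2O[Si](C)(C)C(C)(C)C | intermediate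
10 | trimethylsilyl ester of 11 (not isolated) | O=C[C@@H]1C[C@@H](O[Si](C)(C)C(C)(C)C)[C@](C)(C(=O)O[Si](C)(C)C)OC1(C)C | intermediate
11 | oxane C14 aldehyde / C4 acid | O=C[C@@H]1C[C@@H](O[Si](C)(C)C(C)(C)C)[C@](C)(C(=O)O)OC1(C)C | intermediate
12 | methyl ester of 11 | O=C[C@@H]1C[C@@H](O[Si](C)(C)C(C)(C)C)[C@](C)(C(=O)OC)OC1(C)C | intermediate
13 | vinyl oxane methyl ester | C=C[C@@H]1C[C@@H](O[Si](C)(C)C(C)(C)C)[C@](C)(C(=O)OC)OC1(C)C | intermediate
14 | pent‑3‑yn‑1‑ol | CC#CCCO | starting material
15 | O‑zirconated (E)‑alkenylzirconocene chloride (not isolated) | Cl[Zr](C1C=CC=C1)(C1C=CC=C1)OCC/C=C(\C)[Zr](Cl)(C1C=CC=C1)C1C=CC=C1 | intermediate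
16 | (E)‑4‑iodopent‑3‑en‑1‑ol | OCC/C=C(\C)I | intermediate
17 | (E)‑2,5‑diiodopent‑2‑ene | ICC/C=C(\C)I | intermediate
18 | tert‑butyl acetate | CC(=O)OC(C)(C)C | starting material
19 | lithium enolate of 18 (not isolated) | C=C(O[Li])OC(C)(C)C | intermediate
20 | tert‑butyl (E)‑6‑iodohept‑5‑enoate | CC(C)(C)OC(=O)CCC/C=C(\C)I | intermediate
21 | (E)‑6‑iodohept‑5‑enoic acid | OC(=O)CCC/C=C(\C)I | intermediate
22 | (R)‑4‑benzyl‑1,3‑oxazolidin‑2‑one | O=C1N[C@H](Cc2ccccc2)CO1 | starting material
23 | mixed pivalic anhydride of 21 (not isolated) | CC(C)(C)C(=O)OC(=O)CCC/C=C(\C)I | intermediate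
24 | N‑acyl oxazolidinone | O=C(CCC/C=C(\C)I)N1[C@H](Cc2ccccc2)COC1=O | intermediate
25 | (Z)‑chlorotitanium enolate of 24 (not isolated) | Cl[Ti](Cl)(Cl)O/C(=C\CC/C=C(\C)I)N1[C@H](Cc2ccccc2)COC1=O | intermediate
26 | (2S)‑hydroxymethyl imide | O=C([C@H](CO)CC/C=C(\C)I)N1[C@H](Cc2ccccc2)COC1=O | intermediate
27 | β‑hydroxy Weinreb amide | CON(C)C(=O)[C@H](CO)CC/C=C(\C)I | intermediate
28 | TBS‑protected Weinreb amide vinyl iodide | CON(C)C(=O)[C@H](CO[Si](C)(C)C(C)(C)C)CC/C=C(\C)I | intermediate
29 | B‑alkyl‑9‑BBN from 13 (not isolated) | B1(C2CCCC1CCC2)CC[C@@H]3C[C@@H](O[Si](C)(C)C(C)(C)C)[C@](C)(C(=O)OC)OC3(C)C | intermediate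
30 | coupled methyl ester / Weinreb amide | CON(C)C(=O)[C@H](CO[Si](C)(C)C(C)(C)C)CC/C=C(\C)CC[C@@H]1C[C@@H](O[Si](C)(C)C(C)(C)C)[C@](C)(C(=O)OC)OC1(C)C | intermediate
31 | C4 acid / Weinreb amide | CON(C)C(=O)[C@H](CO[Si](C)(C)C(C)(C)C)CC/C=C(\C)CC[C@@H]1C[C@@H](O[Si](C)(C)C(C)(C)C)[C@](C)(C(=O)O)OC1(C)C | intermediate
32 | vinylmagnesium bromide | C=C[Mg]Br | starting material
33 | bromomagnesium carboxylate / chelated tetrahedral adduct (not isolated) | C=CC(O[Mg]Br)(N(C)OC)[C@H](CO[Si](C)(C)C(C)(C)C)CC/C=C(\C)CC[C@@H]1C[C@@H](O[Si](C)(C)C(C)(C)C)[C@](C)(C(=O)O[Mg]Br)OC1(C)C | intermediate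
34 | seco acid with tethered vinyl ketone (key‑step precursor) | C=CC(=O)[C@H](CO[Si](C)(C)C(C)(C)C)CC/C=C(\C)CC[C@@H]1C[C@@H](O[Si](C)(C)C(C)(C)C)[C@](C)(C(=O)O)OC1(C)C | intermediate
35 | macrocyclic C7 ketone (key‑step product) | CC(C)(C)[Si](C)(C)OC[C@@H]1CC/C=C(\C)CC[C@@H]2C[C@@H](O[Si](C)(C)C(C)(C)C)[C@](C)(CCC1=O)OC2(C)C | intermediate
36 | 3,19‑diol ketone | OC[C@@H]1CC/C=C(\C)CC[C@@H]2C[C@@H](O)[C@](C)(CCC1=O)OC2(C)C | intermediate
37 | 3,19‑diacetate ketone (not isolated) | CC(=O)OC[C@@H]1CC/C=C(\C)CC[C@@H]2C[C@@H](OC(C)=O)[C@](C)(CCC1=O)OC2(C)C | intermediate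
38 | 3‑acetoxy α‑methylene ketone | C=C1CC/C=C(\C)CC[C@@H]2C[C@@H](OC(C)=O)[C@](C)(CCC1=O)OC2(C)C | intermediate
39 | CNP0202897.1 | C=C1CC/C=C(\C)CC[C@@H]2C[C@@H](OC(C)=O)[C@](C)(CC[C@H]1O)OC2(C)C | target

**Step count:** 25 steps in total. The longest linear sequence is 17 steps (steps 1–10 and 19–25); the side‑chain branch is 8 steps (11–18).

**Steps most likely to fail**

1. Step 22. Several processes may outrun the wanted closure:
- intermolecular addition leading to oligomers;
- premature hydrogen abstraction by the C4 radical;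
- transannular capture of the C6 α‑keto radical by C11=C12;
- attack on the wrong face of the radical.

The fallback uses only known reaction types (intermolecular decarboxylative Giese addition, then B‑alkyl Suzuki macrocyclisation). It sets out from 13 and 28 and returns at 35. Ester 13 is cleaved with KOSiMe3 to the vinyl oxane acid F1. Amide 28 is treated with 32 to give the iodo vinyl ketone F2. The two are joined at C4–C5 under the established intermolecular Ir/K2HPO4/blue‑light conditions to give the open‑chain ketone F3, in which the C3 silyl ether alone directs attack to the opposite face. Excess 9‑BBN hydroborates the vinyl group and reduces the ketone to the bis‑boron species F4. This is cyclised at C12–C13 under high dilution with Pd(dppf)Cl2/AsPh3/Cs2CO3 to the macrocyclic carbinol F5 (C7 epimers). Dess–Martin oxidation then gives 35.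

2. Step 5. Closure through the required boat conformer may be sluggish. The C2 silyl ether oxygen may take part with loss of the silyl group, or the ether may revert during demercuration. The fallback closes the ether in the opposite sense, from a C8 alcohol onto the ring alkene. It sets out from 2 and returns at 8. Compound 2 is silylated to the carveol silyl ether F6. Mukaiyama hydration (Co(acac)2, PhSiH3, O2) of the 1,1‑disubstituted alkene gives the tertiary alcohol F7. Iodoetherification with NIS (iodonium on the α face, oxygen attack at the tertiary C1) gives the iodo cineole F8. Radical hydroxylation (Bu3SnH, O2) gives the cineolol F9 (C6 epimers, both usable), and Dess–Martin oxidation gives 8.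

3. Step 25. Reagent control may be mismatched with the conformational bias of the macrocycle, giving poor facial selectivity, or the boron hydride may add to the exomethylene. The fallback relies on substrate control followed by inversion. It sets out from 38 and returns at 39. Luche reduction gives, beside any 39 formed directly, the 7‑epi alcohol F10. Mitsunobu inversion with chloroacetic acid gives the (7R)‑chloroacetate F11. Thiourea/NaHCO3 then removes the chloroacetyl group selectively in the presence of the C3 acetate to give 39.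

**Further compounds**
F1 | step 22 | (2R,3R,5S)‑5‑ethenyl‑2,6,6‑trimethyl‑3‑(TBSO)oxane‑2‑carboxylic acid | C=C[C@@H]1C[C@@H](O[Si](C)(C)C(C)(C)C)[C@](C)(C(=O)O)OC1(C)C
F2 | step 22 | (4S,7E)‑4‑(TBSO‑methyl)‑8‑iodonona‑1,7‑dien‑3‑one | C=CC(=O)[C@H](CO[Si](C)(C)C(C)(C)C)CC/C=C(\C)I
F3 | step 22 | open‑chain C7 ketone with C4–C5 bond, C1 vinyl group and C12 iodide | C=C[C@@H]1C[C@@H](O[Si](C)(C)C(C)(C)C)[C@](C)(CCC(=O)[C@H](CO[Si](C)(C)C(C)(C)C)CC/C=C(\C)I)OC1(C)C
F4 | step 22 | C13 B‑alkyl‑9‑BBN / C7 O‑borinate of reduced F3 | B1(C2CCCC1CCC2)CC[C@@H]3C[C@@H](O[Si](C)(C)C(C)(C)C)[C@](C)(CCC(OB4C5CCCC4CCC5)[C@H](CO[Si](C)(C)C(C)(C)C)CC/C=C(\C)I)OC3(C)C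
F5 | step 22 | 3,19‑bis(TBSO)‑4,15‑epoxycembr‑11‑en‑7‑ol (C7 epimers) | CC(C)(C)[Si](C)(C)OC[C@@H]1CC/C=C(\C)CC[C@@H]2C[C@@H](O[Si](C)(C)C(C)(C)C)[C@](C)(CCC1O)OC2(C)C
F6 | step 5 | cis‑carveol TBS ether | CC1=CC[C@@H](C(C)=C)C[C@H]1O[Si](C)(C)C(C)(C)C
F7 | step 5 | 2β‑(TBSO)‑p‑menth‑6‑en‑8‑ol | CC1=CC[C@@H](C(C)(C)O)C[C@H]1O[Si](C)(C)C(C)(C)C
F8 | step 5 | 6α‑iodo‑2β‑(TBSO)‑1,8‑epoxy‑p‑menthane | C[C@]12OC(C)(C)[C@H](C[C@H]1I)C[C@H]2O[Si](C)(C)C(C)(C)C
F9 | step 5 | 2β‑(TBSO)‑1,8‑epoxy‑p‑menthan‑6‑ol (C6 epimers) | C[C@]12OC(C)(C)[C@H](CC1O)C[C@H]2O[Si](C)(C)C(C)(C)C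
F10 | step 25 | (7S)‑epimer of 39 | C=C1CC/C=C(\C)CC[C@@H]2C[C@@H](OC(C)=O)[C@](C)(CC[C@@H]1O)OC2(C)C
F11 | step 25 | (7R)‑chloroacetate of 39 | C=C1CC/C=C(\C)CC[C@@H]2C[C@@H](OC(C)=O)[C@](C)(CC[C@H]1OC(=O)CCl)OC2(C)C
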